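The runs are calculated on assumed constants; the scatter is artificial.

Product in the ash run is counted against the partner, the limiting reagent: each product takes one of each, and the charge holds 0.120 M of partner beside 0.500 M of starting material. Its share of the starting material therefore has a ceiling of 24.0 %, and what we have to reckon is the small shortfall beneath it.

| flask | starting material | partner | product | time |
|---|---|---|---|---|
| larch | 0.100 M | 0.120 M |  |  |
| oak | 0.0400 M | 0.0600 M |  |  |
| alder | 0.100 M | 0.360 M |  |  |
| birch | 0.100 M | 0.120 M | 0.0500 M |  |
| ash | 0.500 M | 0.120 M |  | 12 min |

| larch run: time / min | larch run: [product] / M | oak run: time / min | oak run: [product] / M | alder run: time / min | alder run: [product] / M | birch run: time / min | birch run: [product] / M |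
|---|---|---|---|---|---|---|---|
| 0.48 | 0.0036 | 0.48 | 0.0017 | 0.48 | 0.0071 | 0.48 | 0.0532 |
| 1.1 | 0.0085 | 1.1 | 0.0029 | 1.1 | 0.0151 | 1.1 | 0.0588 |
| 2.4 | 0.0177 | 2.4 | 0.0053 | 2.4 | 0.0281 | 2.4 | 0.0669 |
| 5.4 | 0.0337 | 5.4 | 0.0106 | 5.4 | 0.0512 | 5.4 | 0.0841 |
| 12 | 0.0573 | 12 | 0.0182 | 12 | 0.0786 | 12 | 0.1057 |

(standard deviation of a reading: 8 × 10⁻⁴ M)

- Overall: starting material + partner -> product.
- Constant volume, constant temperature.
- What is held in complexes is read along with the free species.
- "The second partner" is partner.
- An order is taken over about fifteen percent of the charge, up and down.

- the exponent of [starting material] in the starting rate at the charge of the larch run (at the point where two percent of the starting material have become product) (one fixed amount of product, the same in the runs compared)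
- the exponent of [partner] in the starting rate at the charge of the larch run (at the point where two percent of the starting material have become product)
- the oak run starts with 0.0600 M less of starting material and of partner than the larch run, and with no product. Compared where both hold the same amount of starting material, once fifteen percent of what the oak run was charged with has turned into product, is the oak run faster, slower or alike (within a tenth)?
- product in the ash run at 12 min, as a share of the starting material charged

We build the flask up one process at a time. With the main step alone, the rate is a constant times both concentrations, and we call that constant k_app, the apparent second-order constant, the early rate divided by the two charges, read from the larch run as 0.644 M⁻¹ min⁻¹; the scatter on the reading behind it is 9.41 %. If starting material is held at its charge, partner decays pseudo-first-order and the ash share at 12 min comes to 23.5 %. Letting starting material fall as well, towards 0.380 M at the ceiling, the second-order integral gives a share of 23.0 %, which is lower and leaves a shortfall of 1.00 percentage point.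

Then come the remaining observations. At 1.1 min, the alder run, with 0.360 M of partner instead of 0.120 M, read 0.0151 M against 0.0085 M in the larch run, an average order in partner of 0.523 over that wide span, below one. So k_app depends on partner, but the ash run starts at the partner charge of the larch run and goes down from there, and we keep the larch value. The birch run, charged with 0.0500 M of product, made 0.0557 M in 12 min against 0.0573 M in the larch run, so we expect the oak and larch runs to be alike at equal composition. We commit to 23.0 %.

The forecast, on the ground that “A pre-equilibrium fits”, gives orders of 0.8 in starting material and 0.72 in partner, alike for the oak run, and 20 % for the ash run, a lower share than ours.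

The flask gives orders of 0.93 and 0.58, alike for the oak run, and 23.1 % for the ash run.

    starting material + partner → product + by-product (2.136 M⁻¹ min⁻¹)
    starting material + partner ⇌ idle substrate-reagent adduct, settled at all times (4.710 M⁻¹)
    2 partner ⇌ idle reagent dimer, settled at all times (12.90 M⁻¹)

In the ash run the shortfall is 0.90 points against our 1.00 point. Carried to the alder run, k_app gives a rate of 0.0232 M min⁻¹, but that run stands at 0.014 M min⁻¹, lower, which puts its own k_app at 0.382 M⁻¹ min⁻¹. Because two partner join to idle reagent dimer, the order in partner at the larch charge is 0.58, against 0.77 in the run without that joining.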